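The numbers of this flask are those of an exercise; the rest is arithmetic.

5500 is the ratio of Ptn2 to Byp that the balance holds north-east while Ptn stands at its charge.

    Sbt + Tgt → Sid (k1 = 0.014 M⁻¹ s⁻¹)
    Sbt + Ptn → Byp + Tgt (k2 = 0.017 M⁻¹ s⁻¹)
    Ptn + Byp ⇌ Ptn2, settled at all times (K3 = 2.6 × 10⁵ M⁻¹)

the same everywhere: Ptn 21.0 mM; time 1.0 h

| run | Sbt |
|---|---|
| north-east | 10 mM |
| west | 20 mM |
| south-east | 40 mM |

- [Tgt] at the end for north-east, west, south-east, in this order
- the shape of the row from first to last (rises, then falls / falls all the way / falls, then rises / hardly changes / rises all the way)

- percent here means Sbt units held: one Sid counts as two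
- "hardly changes" means that all values lie within two and a half points (for a concentration: within two and a half percent of the largest)
- run time (north-east): 1.0 h

So we count two Ptn for each pass through the making step: one reacts and one binds the Byp released. This gives the quantity we carry, the reach: the fraction of the Sbt charge that goes through that step if each Byp binds a Ptn, the Ptn charge divided by two Sbt charges.

north-east 105%, west 52.5%, south-east 26.2%

The making step runs pseudo-first-order in Sbt while free Ptn stands near its charge. With Ptn charged at 21.0 mM in north-east, west and south-east, the curve of passes starts on one slope:

slope = 1.29 h⁻¹ of the Sbt charge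

The knee comes where that slope would meet the reach:

north-east 0.817 h, west 0.408 h, south-east 0.204 h

Beyond its knee the south-east curve should flatten towards its reach. Tgt follows a different curve: the loss step, Sbt + Tgt to Sid, uses it up as well. With Sbt as charged, its half-life is:

north-east 1.4 h, west 0.688 h, south-east 0.344 h

South-east, the knee comes before that half-life and both come before the end of the run, so Tgt should turn down there. North-east, the half-life outlasts the run, so Tgt should still be climbing. We expect the row to rise and then fall, but our reckoning stops at that shape.

The forecast goes further, with 4.6 mM, 5.6 mM and 3.7 mM, rises, then falls, on the ground that “each Byp formed locks away a second Ptn”. That is our reach in its own words.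

The flask gives 4.66 mM, 5.64 mM and 3.69 mM, rises, then falls.

North-east, Tgt is made, net, 7.29 times faster than it is used up at 0.296 h and 2.61 times faster at 1.00 h, and the passes, Tgt plus 0.5 of Sid, stand at 55.1%, which over the reach makes 52.5% of the Ptn spent, against 52.5% in the flask. South-east at 1.00 h, the passes stand at 25.5% against a reach of 26.2%, with 3.1% of the Ptn left and 9.23% of the Sbt charge held as Tgt.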